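We follow time first, because we want as much as possible of Q, the species formed on the way from substrate X to product J, at the end of 25 h. G is the catalyst, D the reagent and L a further species.

| flask | X | D | L | G | remark | time |
|---|---|---|---|---|---|---|
| delta | 0.037 M | 0.0444 M | 1.85 mM | 0.13 mM | run made earlier |  |
| alpha | 0.037 M | 0.0444 M | 0.93 mM | 0.13 mM | run made earlier |  |
| epsilon | 0.037 M | 0.0444 M | 3.7 mM | 0.13 mM | run made earlier |  |
| cedar | 0.037 M | 0.0444 M (fed, over 20.0 h) | 1.85 mM | 0.13 mM | all but D at the start; D goes in evenly over 20.0 h, the run ends at 25 h | 25 h |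
| ash | 0.037 M | 0.0444 M | 1.85 mM | 0.13 mM | a closed flask charged with all of it at once and left for 25 h | 25 h |
| maple | 0.037 M (fed, over 20.0 h) | 0.0444 M | 1.85 mM | 0.13 mM | all but X at the start; X goes in evenly over 20.0 h, the run ends at 25 h | 25 h |
| larch | 0.037 M | 0.0444 M | 1.85 mM | 0.13 mM | a single well-mixed tank run continuously and read at steady state, 25 h in it on average |  |

| run | time / h | Q / % | J / % |
|---|---|---|---|
| delta | 3.00 | 31 | 3 |
| delta | 8.00 | 25 | 12 |
| delta | 15.0 | 23 | 17 |
| delta | 25.0 | 21 | 25 |
| alpha | 3.00 | 26 | 3 |
| alpha | 8.00 | 27 | 10 |
| alpha | 15.0 | 23 | 17 |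
| alpha | 25.0 | 18 | 26 |
| epsilon | 6.00 | 23 | 10 |
| epsilon | 12.0 | 21 | 9 |
| epsilon | 20.0 | 25 | 24 |
| epsilon | 25.0 | 15 | 22 |

(scatter of a reading: 2 percentage points)

- the stated concentrations are those of everything mixed, before any reaction; amounts are the same in each set-up
- the analysis behind the earlier runs scatters by 2 percentage points, standard deviation
- the feed brings no volume worth counting
- the earlier runs were made in a closed, stirred flask

1. the set-up with the highest amount of Q at the outlet or at the end, in percent of the X put in ("none" if the first two lie within 2 percentage points) (cedar / ash / maple / larch / none)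
2. amount of Q at the outlet or at the end, in percent of the X put in, cedar
3. amount of Q at the outlet or at the end, in percent of the X put in, ash
4. amount of Q at the outlet or at the end, in percent of the X put in, maple
5. amount of Q at the outlet or at the end, in percent of the X put in, larch

In delta, the closed flask with ash's recipe, J grows by 0.0117 h⁻¹ of the X charged from 3.00 h to 15.0 h. It then grows by 0.00800 h⁻¹ up to 25.0 h, slower by a factor of 1.46. Q sags by a factor of 1.19 from 8.00 h to 25.0 h, and with a scatter of 2 percentage points per reading we cannot tell these two factors apart.

A second number stands beside the rate. Q divided by the part of the X charged that has not become J reads 28.4% at 8.00 h, 27.7% at 15.0 h and 28.0% at 25.0 h. We carry this reading as the share s, the part of what has not become J that stands as Q.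

So we count each point of J not made as returning s of a point to Q, and we reckon that correction. An even feed over 20.0 h brings material in on average 10.0 h late, and we take that as sparing a fed flask the last stretch of delta, at the rate read there. By this estimate that withholds 8 points of J and adds 2.2 points of Q to the 21% read for this recipe. Our reckoning for cedar and maple is therefore 23.2%.

The forecast says none, with cedar 24.5%, ash 20.5%, maple 24.5% and larch 22%, on the ground that “feeding delays formation of Q, so less is lost to J”. Its fed flasks stand 1.3 points above ours.

The flasks give cedar 22.7%, ash 20.3%, maple 23.0% and larch 21.0%, so the answer is none.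

    X + G ⇌ G + Q (K = 0.420, k = 1.10 M⁻¹ s⁻¹)
    G + Q ⇌ E (K = 12.0 M⁻¹, k = 1.00 M⁻¹ s⁻¹)
    D + E → G + J (k = 0.240 M⁻¹ s⁻¹)
    Q + L → Z (k = 0.00310 M⁻¹ s⁻¹)

Here E is G holding Q, and Z comes from Q and L. In maple, X and Q exchange over G with a relaxation half-life of 0.435 h at 25.0 h, short against the 25 h of the run, while J stands at 16.7%. The share s then gives 23.3% of Q for maple, which holds 23.0%. In a further flask, maple with 5.2 × 10⁻⁴ M of G, J reaches 46.1%, so s gives 15.1%, and that flask holds 14.7%.

All runs were computed on assumed constants, and the scatter is random.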